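**Strategy.** Tetralin numbering is used: C1 carries the pendant aryl group, C2 and C3 the methyl groups, C4 is the CH2, and C4a/C8a are the fused aromatic carbons. Cutting the C4–C4a bond reveals two hidden symmetries: C1 then carries two identical 3,4-dimethoxyphenyl groups, and the cis C2/C3 dimethyl pair is the backbone of meso-2,3-dimethylsuccinic acid. The precursor of the key step is therefore (2S,3S)-4,4-bis(3,4-dimethoxyphenyl)-2,3-dimethylbutanoic acid, reached by catalytic enantioselective arylation of the meso anhydride. In one operation a reductive Friedel–Crafts cyclization closes the six-membered carbocycle at C4–C4a, chooses one of the two diastereotopic aryl rings so that C1 becomes a stereocenter trans to the C2 methyl group, and removes the acyl oxygen.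

Key step: step 5

Assumption: the absolute sense of the desymmetrization in step 2 is fixed by the choice of ligand enantiomer; the enantiomer that arylates the carbonyl group on the (R)-configured carbon of 2 is used, and its identity is to be confirmed on the first batch.

**Step 1**
Reactants: 1 meso-2,3-dimethylsuccinic acid
Product: 2 cis-2,3-dimethylsuccinic anhydride ((3R,4S)-3,4-dimethyloxolane-2,5-dione)
Conditions: AcCl, reflux
Reagents that add atoms: none
Why: Cyclodehydration of a 1,4-diacid by an acyl chloride should give the five-membered cyclic anhydride without touching either stereocenter, so the cis (meso) relationship is kept.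

**Step 2**
Reactants: 2 cis-2,3-dimethylsuccinic anhydride; 3 4-bromo-1,2-dimethoxybenzene
Product: 6 (2S,3R)-4-(3,4-dimethoxyphenyl)-2,3-dimethyl-4-oxobutanoic acid, via (3,4-dimethoxyphenyl)lithium 4 (not isolated), via (3,4-dimethoxyphenyl)zinc triflate 5 (not isolated)
Conditions: 3, n-BuLi, THF, −78 °C; Zn(OTf)2, −78 °C → rt; then 2, [Rh(cod)Cl]2 (cat., cod = 1,5-cyclooctadiene), TADDOL-derived N,N-dimethylphosphoramidite (cat.), THF/DMF, 50 °C; aq. HCl
Reagents that add atoms: none
Why: Bromine–lithium exchange and transmetalation give an arylzinc that should undergo rhodium-catalyzed enantioselective acyl cross-coupling with the meso anhydride (enantiotopic-group-selective desymmetrization), in which the chiral monovalent rhodium catalyst inserts into only one of the two enantiotopic C(O)–O bonds; no new stereocenter forms, the two existing ones become (2S,3R), and the arylzinc does not add to the ketone produced.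

**Step 3**
Reactants: 6 (2S,3R)-4-(3,4-dimethoxyphenyl)-2,3-dimethyl-4-oxobutanoic acid; 7 (3,4-dimethoxyphenyl)magnesium bromide (commercial solution in THF)
Product: 9 (3S,4R)-5,5-bis(3,4-dimethoxyphenyl)-3,4-dimethyloxolan-2-one, via hydroxy acid 8 (not isolated)
Conditions: 7 (3 equiv), CeCl3 (anhydrous), THF, −78 → 0 °C; sat. aq. NH4Cl; then PPTS (cat.), CH2Cl2, rt
Reagents that add atoms: none
Why: The first equivalent of the Grignard reagent deprotonates the acid, and the weakly basic organocerium species formed with CeCl3 should then add 1,2 to the enolizable aryl ketone rather than enolize it (cerium-mediated Grignard addition), after which the tertiary gamma-hydroxy acid should close to the gamma-lactone under mild acid; the new carbinol carbon bears two identical aryl groups and is no stereocenter, and the two methyl-bearing centers are not touched.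

**Step 4**
Reactants: 9 (3S,4R)-5,5-bis(3,4-dimethoxyphenyl)-3,4-dimethyloxolan-2-one
Product: 10 (2S,3S)-4,4-bis(3,4-dimethoxyphenyl)-2,3-dimethylbutanoic acid
Conditions: H2 (3 atm), Pd/C, EtOAc/AcOH, rt
Reagents that add atoms: none
Why: Catalytic hydrogenolysis of the doubly benzylic C–O bond of an ester, as in the cleavage of diphenylmethyl esters, should open the lactone to the acid without an acid strong enough to ionize the diarylcarbinyl position, so the neighbouring stereocenter is kept and the new methine, with two identical aryl groups, is no stereocenter.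

**Step 5**
Reactants: 10 (2S,3S)-4,4-bis(3,4-dimethoxyphenyl)-2,3-dimethylbutanoic acid
Product: 13 (1R,2R,3R)-1-(3,4-dimethoxyphenyl)-6,7-dimethoxy-2,3-dimethyl-1,2,3,4-tetrahydronaphthalene, via mixed trifluoroacetic anhydride 11 (not isolated), via tetralone 12 (not isolated)
Conditions: TFAA, TFA, CH2Cl2, 0 °C → rt; then Et3SiH, rt
Reagents that add atoms: none
Why: The acid is converted into its mixed trifluoroacetic anhydride, which ionizes to an acylium ion that attacks, ortho to C1 and para to a methoxy group, one of the two 3,4-dimethoxyphenyl rings on C1; the resulting aryl ketone is then reduced to CH2 in the same flask by ionic hydrogenation with Et3SiH/TFA. The closest known reaction type is the intramolecular Friedel–Crafts acylation of 4,4-diarylbutanoic acids to 4-aryl-1-tetralones, followed by silane/acid deoxygenation of an electron-rich aryl ketone. The ring closes in a six-membered mode, exo with respect to the acylium C≡O, with the attacked arene bond C4a=C8a ending inside the new ring. C1 becomes a stereocenter only in this step, by choice between two diastereotopic aryl groups under control of the C2 stereocenter: closure through the ring that leaves the free aryl group pseudo-axial and anti to the C2 methyl group avoids both the aryl/methyl gauche contact and the peri clash with C8–H, so the 1,2-trans isomer should prevail. The step needs this diastereotopic-group selectivity, para-to-methoxy regioselectivity (the other ortho site, between the side chain and a methoxy group, is hindered), and retention at C3, which base-free acidic conditions and fast hydride capture of the protonated ketone and of the C4 benzylic cation should secure. C2 and C3 are carried unchanged from acid 10.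

**Compound list**
1 | meso-2,3-dimethylsuccinic acid ((2R,3S)-2,3-dimethylbutanedioic acid) | OC(=O)[C@H](C)[C@H](C)C(=O)O | starting material
2 | cis-2,3-dimethylsuccinic anhydride ((3R,4S)-3,4-dimethyloxolane-2,5-dione) | O=C1OC(=O)[C@H](C)[C@@H]1C | intermediate
3 | 4-bromo-1,2-dimethoxybenzene | COc1ccc(Br)cc1OC | starting material
4 | (3,4-dimethoxyphenyl)lithium | [Li]c1ccc(OC)c(OC)c1 | intermediate
5 | (3,4-dimethoxyphenyl)zinc trifluoromethanesulfonate | COc1ccc([Zn]OS(=O)(=O)C(F)(F)F)cc1OC | intermediate
6 | (2S,3R)-4-(3,4-dimethoxyphenyl)-2,3-dimethyl-4-oxobutanoic acid | COc1ccc(C(=O)[C@H](C)[C@H](C)C(=O)O)cc1OC | intermediate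
7 | (3,4-dimethoxyphenyl)magnesium bromide | COc1ccc([Mg]Br)cc1OC | starting material
8 | (2S,3R)-4,4-bis(3,4-dimethoxyphenyl)-4-hydroxy-2,3-dimethylbutanoic acid | COc1ccc(C(O)(c2ccc(OC)c(OC)c2)[C@H](C)[C@H](C)C(=O)O)cc1OC | intermediate
9 | (3S,4R)-5,5-bis(3,4-dimethoxyphenyl)-3,4-dimethyloxolan-2-one | COc1ccc(C2(c3ccc(OC)c(OC)c3)OC(=O)[C@@H](C)[C@H]2C)cc1OC | intermediate
10 | (2S,3S)-4,4-bis(3,4-dimethoxyphenyl)-2,3-dimethylbutanoic acid | COc1ccc(C(c2ccc(OC)c(OC)c2)[C@H](C)[C@H](C)C(=O)O)cc1OC | intermediate
11 | (2S,3S)-4,4-bis(3,4-dimethoxyphenyl)-2,3-dimethylbutanoic trifluoroacetic anhydride | COc1ccc(C(c2ccc(OC)c(OC)c2)[C@H](C)[C@H](C)C(=O)OC(=O)C(F)(F)F)cc1OC | intermediate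
12 | (2S,3S,4R)-4-(3,4-dimethoxyphenyl)-6,7-dimethoxy-2,3-dimethyl-3,4-dihydronaphthalen-1(2H)-one | COc1ccc([C@@H]2c3cc(OC)c(OC)cc3C(=O)[C@@H](C)[C@H]2C)cc1OC | intermediate
13 | (1R,2R,3R)-1-(3,4-dimethoxyphenyl)-6,7-dimethoxy-2,3-dimethyl-1,2,3,4-tetrahydronaphthalene (1,2-trans, 2,3-cis) | COc1ccc([C@@H]2c3cc(OC)c(OC)cc3C[C@@H](C)[C@H]2C)cc1OC | target

**Step count and risks**
Total steps: 5. Longest linear sequence: 5 steps (1 → 2 → 6 → 9 → 10 → 13).

Step 5 (key step). What may go wrong: loss of configuration at C3, either by enolization of tetralone 12 in the acidic medium or by proton loss from the C4 benzylic cation during silane reduction followed by unselective reprotonation. Incomplete discrimination between the two aryl rings would show as the 1,2-cis isomer. The fallback sets out from 10 and comes back at 13. LiAlH4 in THF should reduce 10 to (2S,3S)-4,4-bis(3,4-dimethoxyphenyl)-2,3-dimethylbutan-1-ol F6. Tf2O and 2,6-di-tert-butyl-4-methylpyridine in CH2Cl2 at −78 °C should give (2S,3S)-4,4-bis(3,4-dimethoxyphenyl)-2,3-dimethylbutyl trifluoromethanesulfonate F7. On warming in (CF3)2CHOH, this should close by aryl-assisted displacement (intramolecular Friedel–Crafts alkylation by a primary sulfonate) to 13. Neither a carbonyl group nor a C4 cation appears on this path, so C3 cannot epimerize.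

Step 2. What may go wrong: weak discrimination between the two enantiotopic carbonyl groups, or slow transmetalation of the electron-rich arylzinc. A small shortfall in enantiomeric purity could be removed by recrystallization of lactone 9. The fallback sets out from 2 and comes back at 6. Cinchona-alkaloid-mediated alcoholysis of 2 with benzyl alcohol in toluene at low temperature (quinine or quinidine, whichever places the ester on the (S)-carbon) should give (2R,3S)-4-(benzyloxy)-2,3-dimethyl-4-oxobutanoic acid F1. Oxalyl chloride with catalytic DMF should give benzyl (2S,3R)-4-chloro-2,3-dimethyl-4-oxobutanoate F2. Acyl Negishi coupling of F2 with arylzinc 5 (prepared from 3 as in step 2) under Pd(PPh3)4 catalysis in THF should give benzyl (2S,3R)-4-(3,4-dimethoxyphenyl)-2,3-dimethyl-4-oxobutanoate F3. Hydrogenolysis of the benzyl ester (H2, Pd/C, EtOAc) should then give 6.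

Step 4. What may go wrong: slow hydrogenolysis at the hindered tertiary carbon, or ionization to the diarylcarbenium ion followed by proton loss and unselective return, which would scramble the adjacent stereocenter. The fallback sets out from 6 and comes back at 10. NaBH4 in aqueous methanolic NaOH should reduce the ketone to (2S,3R)-4-(3,4-dimethoxyphenyl)-4-hydroxy-2,3-dimethylbutanoic acid F4 (either configuration at the carbinol carbon). On acidification F4 should lactonize to (3S,4R)-5-(3,4-dimethoxyphenyl)-3,4-dimethyloxolan-2-one F5. Friedel–Crafts alkylation of 1,2-dimethoxybenzene (excess) with F5 under TfOH in CH2Cl2 at low temperature should open the lactone at the benzylic carbon and give 10 directly, with no tertiary C–O bond to reduce.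

**Further compounds**
F1 | step 2 | (2R,3S)-4-(benzyloxy)-2,3-dimethyl-4-oxobutanoic acid | OC(=O)[C@H](C)[C@H](C)C(=O)OCc1ccccc1
F2 | step 2 | benzyl (2S,3R)-4-chloro-2,3-dimethyl-4-oxobutanoate | ClC(=O)[C@H](C)[C@H](C)C(=O)OCc1ccccc1
F3 | step 2 | benzyl (2S,3R)-4-(3,4-dimethoxyphenyl)-2,3-dimethyl-4-oxobutanoate | COc1ccc(C(=O)[C@H](C)[C@H](C)C(=O)OCc2ccccc2)cc1OC
F4 | step 4 | (2S,3R)-4-(3,4-dimethoxyphenyl)-4-hydroxy-2,3-dimethylbutanoic acid (either configuration at C4) | COc1ccc(C(O)[C@H](C)[C@H](C)C(=O)O)cc1OC
F5 | step 4 | (3S,4R)-5-(3,4-dimethoxyphenyl)-3,4-dimethyloxolan-2-one (either configuration at C5) | COc1ccc(C2OC(=O)[C@@H](C)[C@H]2C)cc1OC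
F6 | step 5 | (2S,3S)-4,4-bis(3,4-dimethoxyphenyl)-2,3-dimethylbutan-1-ol | COc1ccc(C(c2ccc(OC)c(OC)c2)[C@H](C)[C@H](C)CO)cc1OC
F7 | step 5 | (2S,3S)-4,4-bis(3,4-dimethoxyphenyl)-2,3-dimethylbutyl trifluoromethanesulfonate | COc1ccc(C(c2ccc(OC)c(OC)c2)[C@H](C)[C@H](C)COS(=O)(=O)C(F)(F)F)cc1OC
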